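**Retrosynthetic overview**

- Target 17 ← pentabenzyl (2S)-flavanone 16 (hydrogenolysis of five benzyl ethers) ← flavan-4-ol 15 ← 4-methoxyflavan 14, so C4 is carried at the alcohol oxidation level.
- Structural feature used: in ring C (O1–C2–C3–C4–C4a–C8a), O1 and C4 sit on the adjacent ring-A carbons C8a and C4a, which is a salicylaldehyde pattern, and C2–C3 with its aryl group is the vinyl unit of a ring-B styrene. Ring C is therefore cut at O1–C2 and C3–C4 into the O-methyl ortho-quinone methide cation from acetal 13 (made in the flask from aldehyde 3) and styrene 12.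
- Styrene 12 ← Wittig methylenation of biaryl aldehyde 11 ← Suzuki coupling of 6-iodoflavone 7 (C6 of the apigenin unit) with boronate 10 (C3' of ring B).
- 7 comes from apigenin (7,4'-dibenzylation, iodination at C6 next to the free 5-OH, 5-O-benzylation); 10 from 3-bromo-4-hydroxybenzaldehyde; 3 from 2,4,6-trihydroxybenzaldehyde.
- Ring order: the flavone rings arrive with apigenin; ring C of the flavanone is the only ring built and is closed last, in the key step.

Key step: step 10

Assumption: the sense of induction of the confined acid cannot be derived for this new substrate pair; the catalyst is used as the enantiomer that a trial shows to give 2S.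

**Route**

Step 1
Reactants: 1 2,4,6-trihydroxybenzaldehyde
Product: 2 4-(benzyloxy)-2,6-dihydroxybenzaldehyde
Conditions: BnBr (1.0 equiv), K2CO3 (1.0 equiv), DMF, 0 °C to rt
Reagents that add atoms: benzyl bromide, BrCc1ccccc1
Why: Williamson etherification; the 4-OH is the most acidic hydroxyl and the only one not hydrogen-bonded to the aldehyde, so one equivalent of base and halide should alkylate it first.

Step 2
Reactants: 2 4-(benzyloxy)-2,6-dihydroxybenzaldehyde
Product: 3 4-(benzyloxy)-2-hydroxy-6-methoxybenzaldehyde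
Conditions: MeI (1.1 equiv), K2CO3 (1.1 equiv), acetone, rt
Reagents that add atoms: iodomethane, CI
Why: Williamson methylation of one of two equivalent hydroxyls; the hydroxyl that remains is locked in a hydrogen bond to the aldehyde and is much less reactive, so the reaction should stop at the mono-ether.

Step 3
Reactants: 4 apigenin
Product: 5 7-(benzyloxy)-2-[4-(benzyloxy)phenyl]-5-hydroxy-4H-chromen-4-one
Conditions: BnBr (2.2 equiv), K2CO3 (2.5 equiv), DMF, rt
Reagents that add atoms: benzyl bromide, BrCc1ccccc1
Why: Williamson etherification; the 7-OH and 4'-OH react at room temperature while the 5-OH, chelated to the C4 carbonyl, stays free.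

Step 4
Reactants: 5 7-(benzyloxy)-2-[4-(benzyloxy)phenyl]-5-hydroxy-4H-chromen-4-one
Product: 6 7-(benzyloxy)-2-[4-(benzyloxy)phenyl]-5-hydroxy-6-iodo-4H-chromen-4-one
Conditions: BnMe3N·ICl2 (1.1 equiv), CaCO3, CH2Cl2/MeOH, rt
Reagents that add atoms: benzyltrimethylammonium dichloroiodate, C[N+](C)(C)Cc1ccccc1.Cl[I-]Cl
Why: Electrophilic aromatic iodination; with the 5-OH free and the 7-oxygen alkylated, attack is directed to C6, ortho to the free phenol, which is the established regiochemistry for 5-hydroxy-7-alkoxyflavones with this reagent.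

Step 5
Reactants: 6 7-(benzyloxy)-2-[4-(benzyloxy)phenyl]-5-hydroxy-6-iodo-4H-chromen-4-one
Product: 7 5,7-bis(benzyloxy)-2-[4-(benzyloxy)phenyl]-6-iodo-4H-chromen-4-one
Conditions: BnBr (1.5 equiv), K2CO3 (2 equiv), DMF, 60 °C
Reagents that add atoms: benzyl bromide, BrCc1ccccc1
Why: Williamson etherification under more forcing conditions; the chelated, hindered 5-OH is alkylated once heat and a polar aprotic solvent are used, which removes the last free phenol before the coupling, the acid step and the oxidation.

Step 6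
Reactants: 8 3-bromo-4-hydroxybenzaldehyde
Product: 9 4-(benzyloxy)-3-bromobenzaldehyde
Conditions: BnBr (1.1 equiv), K2CO3 (1.5 equiv), DMF, rt
Reagents that add atoms: benzyl bromide, BrCc1ccccc1
Why: Williamson etherification of an acidic para-formyl phenol, with no competing site.

Step 7
Reactants: 9 4-(benzyloxy)-3-bromobenzaldehyde
Product: 10 4-(benzyloxy)-3-(4,4,5,5-tetramethyl-1,3,2-dioxaborolan-2-yl)benzaldehyde
Conditions: B2pin2 (1.1 equiv), PdCl2(dppf) (3 mol%), KOAc (3 equiv), 1,4-dioxane, 85 °C
Reagents that add atoms: bis(pinacolato)diboron, CC1(C)OB(B2OC(C)(C)C(C)(C)O2)OC1(C)C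
Why: Miyaura borylation; the aryl bromide is activated by the para-formyl group and the aldehyde is tolerated under the weakly basic acetate conditions.

Step 8
Reactants: 7 5,7-bis(benzyloxy)-2-[4-(benzyloxy)phenyl]-6-iodo-4H-chromen-4-one; 10 4-(benzyloxy)-3-(4,4,5,5-tetramethyl-1,3,2-dioxaborolan-2-yl)benzaldehyde
Product: 11 4-(benzyloxy)-3-{5,7-bis(benzyloxy)-2-[4-(benzyloxy)phenyl]-4-oxo-4H-chromen-6-yl}benzaldehyde
Conditions: 10 (1.3 equiv), Pd(OAc)2 (5 mol%), SPhos (10 mol%), K3PO4 (3 equiv), toluene/H2O 10:1, 90 °C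
Reagents that add atoms: none
Why: Suzuki–Miyaura coupling to a tri-ortho-substituted biaryl with a dialkylbiarylphosphine ligand suited to such cases; the doubly ortho-oxygenated flavone carbon carries the iodide and not the boron, because a 2,6-dialkoxyarylboron species would protodeboronate readily.

Step 9
Reactants: 11 4-(benzyloxy)-3-{5,7-bis(benzyloxy)-2-[4-(benzyloxy)phenyl]-4-oxo-4H-chromen-6-yl}benzaldehyde
Product: 12 5,7-bis(benzyloxy)-6-[2-(benzyloxy)-5-vinylphenyl]-2-[4-(benzyloxy)phenyl]-4H-chromen-4-one
Conditions: Ph3PCH3Br (1.3 equiv), KOtBu (1.25 equiv), THF, 0 °C; then 11, −20 to 0 °C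
Reagents that add atoms: methyltriphenylphosphonium bromide, C[P+](c1ccccc1)(c1ccccc1)c1ccccc1.[Br-]
Why: Wittig methylenation; the aryl aldehyde is far more electrophilic than the vinylogous-ester carbonyl of the flavone, so a small excess of ylide at low temperature should react at the aldehyde only.

Step 10
Reactants: 3 4-(benzyloxy)-2-hydroxy-6-methoxybenzaldehyde; 12 5,7-bis(benzyloxy)-6-[2-(benzyloxy)-5-vinylphenyl]-2-[4-(benzyloxy)phenyl]-4H-chromen-4-one
Product: 14 (2S)-7-(benzyloxy)-4,5-dimethoxy-2-aryl-chromane (aryl = 4-(benzyloxy)-3-{5,7-bis(benzyloxy)-2-[4-(benzyloxy)phenyl]-4-oxo-4H-chromen-6-yl}phenyl; C4 epimer mixture), via dimethyl acetal 13 (not isolated)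
Conditions: 12, HC(OMe)3 (2 equiv), IDPi acid (imidodiphosphorimidate from two 3,3'-diaryl-BINOL units, N-triflyl groups; 10 mol%; its enantiomer chosen for the 2S flavan), 5 Å MS, CH2Cl2, −40 °C; 3 (1.3 equiv) added slowly; Et3N quench at −40 °C
Reagents that add atoms: trimethyl orthoformate, COC(OC)OC
Why: Proposed new method: the acid protonates a methoxy group of acetal 13 and methanol leaves, giving the O-methyl oxocarbenium ion (the O-protonated 4-methoxy ortho-quinone methide) as a contact ion pair with the chiral imidodiphosphorimidate anion, to which the phenol OH is hydrogen-bonded; the CH2 terminus of styrene 12 adds to the methide carbon (C3–C4) and the resulting para-benzyloxybenzyl cation is captured by the phenol oxygen (O1–C2), returning the proton to the catalyst. The closest known reaction types are the achiral acid-catalysed three-component coupling of salicylaldehydes, trimethyl orthoformate and styrenes to 4-methoxyflavans and the chiral-acid-catalysed [4+2] cycloadditions of ortho-quinone methides, including intramolecular ones of O-alkyl oxocarbenium species made from salicylaldehydes, with electron-rich alkenes. Ring C closes as the second half of a stepwise polar [4+2], a six-membered capture of the benzylic cation by oxygen (6-exo-trig with respect to the para-quinone-methide form of that cation). C2 is fixed in this C–O closure, where the confined anion bound to both the cation and the phenol must expose one face of the benzylic carbon to oxygen whatever the configuration at C4; C4 forms as an epimer mixture and is erased in step 12. The step needs Markovnikov regioselectivity, which the para-benzyloxy group of ring B secures, preference for the styrene over Friedel–Crafts attack by electron-rich ring A, which low temperature and slow addition of the formyl-deactivated aldehyde (keeping the acetal concentration low) should favour, and no re-ionisation of the product at C2–O1, which the low temperature and the cold amine quench are meant to prevent. The basic flavone carbonyl of 12 will buffer the acid, which should be tolerable because the 2,4,6-trioxygenated acetal ionises very easily, and is the reason for the raised catalyst loading.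

Step 11
Reactants: 14 (2S)-7-(benzyloxy)-4,5-dimethoxy-2-aryl-chromane (C4 epimer mixture)
Product: 15 (2S)-7-(benzyloxy)-5-methoxy-2-aryl-chroman-4-ol (same aryl group; C4 epimer mixture)
Conditions: PPTS (0.2 equiv), THF/H2O 4:1, high dilution, rt
Reagents that add atoms: water, O
Why: Acid-catalysed SN1 solvolysis; the C4 methyl ether ionises easily to a cation stabilised by O1, the 5-methoxy and the 7-benzyloxy groups and is captured by the large excess of water, while the much less stabilised C2–O1 bond is not ionised by this weak acid, so C2 is untouched.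

Step 12
Reactants: 15 (2S)-7-(benzyloxy)-5-methoxy-2-aryl-chroman-4-ol (C4 epimer mixture)
Product: 16 (2S)-7-(benzyloxy)-2-(4-(benzyloxy)-3-{5,7-bis(benzyloxy)-2-[4-(benzyloxy)phenyl]-4-oxo-4H-chromen-6-yl}phenyl)-5-methoxychroman-4-one
Conditions: Dess–Martin periodinane (1.5 equiv), pyridine (4 equiv), CH2Cl2, 0 °C to rt
Reagents that add atoms: none
Why: Dess–Martin oxidation of a secondary benzylic alcohol; both C4 epimers converge on the one ketone, no free phenol is present, and the buffered, non-basic medium avoids the retro-oxa-Michael opening that would racemise C2.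

Step 13
Reactants: 16 pentabenzyl (2S)-flavanone
Product: 17 (2S)-7-hydroxy-2-{4-hydroxy-3-[5,7-dihydroxy-2-(4-hydroxyphenyl)-4-oxo-4H-chromen-6-yl]phenyl}-5-methoxychroman-4-one (target)
Conditions: H2 (1 atm), Pd/C (10%), THF/MeOH 1:1, rt, stopped when debenzylation is complete
Reagents that add atoms: none
Why: Catalytic hydrogenolysis; aryl benzyl ethers cleave faster than the flavone C2=C3 bond or the aryl ketone is reduced, the methyl ether is inert, and the neutral medium leaves the C2 stereocentre intact.

**Compound list**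

1 | 2,4,6-trihydroxybenzaldehyde | O=Cc1c(O)cc(O)cc1O | starting material
2 | 4-(benzyloxy)-2,6-dihydroxybenzaldehyde | O=Cc1c(O)cc(OCc2ccccc2)cc1O | intermediate
3 | 4-(benzyloxy)-2-hydroxy-6-methoxybenzaldehyde | COc1cc(OCc2ccccc2)cc(O)c1C=O | intermediate
4 | apigenin | O=c1cc(-c2ccc(O)cc2)oc2cc(O)cc(O)c12 | starting material
5 | 7-(benzyloxy)-2-[4-(benzyloxy)phenyl]-5-hydroxy-4H-chromen-4-one | O=c1cc(-c2ccc(OCc3ccccc3)cc2)oc2cc(OCc3ccccc3)cc(O)c12 | intermediate
6 | 7-(benzyloxy)-2-[4-(benzyloxy)phenyl]-5-hydroxy-6-iodo-4H-chromen-4-one | O=c1cc(-c2ccc(OCc3ccccc3)cc2)oc2cc(OCc3ccccc3)c(I)c(O)c12 | intermediate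
7 | 5,7-bis(benzyloxy)-2-[4-(benzyloxy)phenyl]-6-iodo-4H-chromen-4-one | O=c1cc(-c2ccc(OCc3ccccc3)cc2)oc2cc(OCc3ccccc3)c(I)c(OCc3ccccc3)c12 | intermediate
8 | 3-bromo-4-hydroxybenzaldehyde | O=Cc1ccc(O)c(Br)c1 | starting material
9 | 4-(benzyloxy)-3-bromobenzaldehyde | O=Cc1ccc(OCc2ccccc2)c(Br)c1 | intermediate
10 | 4-(benzyloxy)-3-(4,4,5,5-tetramethyl-1,3,2-dioxaborolan-2-yl)benzaldehyde | O=Cc1ccc(OCc2ccccc2)c(B2OC(C)(C)C(C)(C)O2)c1 | intermediate
11 | 4-(benzyloxy)-3-{5,7-bis(benzyloxy)-2-[4-(benzyloxy)phenyl]-4-oxo-4H-chromen-6-yl}benzaldehyde | O=Cc1ccc(OCc2ccccc2)c(-c2c(OCc3ccccc3)cc3oc(-c4ccc(OCc5ccccc5)cc4)cc(=O)c3c2OCc2ccccc2)c1 | intermediate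
12 | 5,7-bis(benzyloxy)-6-[2-(benzyloxy)-5-vinylphenyl]-2-[4-(benzyloxy)phenyl]-4H-chromen-4-one | C=Cc1ccc(OCc2ccccc2)c(-c2c(OCc3ccccc3)cc3oc(-c4ccc(OCc5ccccc5)cc4)cc(=O)c3c2OCc2ccccc2)c1 | intermediate
13 | 5-(benzyloxy)-2-(dimethoxymethyl)-3-methoxyphenol (formed in the flask, not isolated) | COc1cc(OCc2ccccc2)cc(O)c1C(OC)OC | intermediate
14 | (2S)-7-(benzyloxy)-4,5-dimethoxy-2-(4-(benzyloxy)-3-{5,7-bis(benzyloxy)-2-[4-(benzyloxy)phenyl]-4-oxo-4H-chromen-6-yl}phenyl)chromane, C4 epimer mixture | COc1cc(OCc2ccccc2)cc2c1C(OC)C[C@@H](c1ccc(OCc3ccccc3)c(-c3c(OCc4ccccc4)cc4oc(-c5ccc(OCc6ccccc6)cc5)cc(=O)c4c3OCc3ccccc3)c1)O2 | intermediate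
15 | (2S)-7-(benzyloxy)-5-methoxy-2-(4-(benzyloxy)-3-{5,7-bis(benzyloxy)-2-[4-(benzyloxy)phenyl]-4-oxo-4H-chromen-6-yl}phenyl)chroman-4-ol, C4 epimer mixture | COc1cc(OCc2ccccc2)cc2c1C(O)C[C@@H](c1ccc(OCc3ccccc3)c(-c3c(OCc4ccccc4)cc4oc(-c5ccc(OCc6ccccc6)cc5)cc(=O)c4c3OCc3ccccc3)c1)O2 | intermediate
16 | (2S)-7-(benzyloxy)-2-(4-(benzyloxy)-3-{5,7-bis(benzyloxy)-2-[4-(benzyloxy)phenyl]-4-oxo-4H-chromen-6-yl}phenyl)-5-methoxychroman-4-one | COc1cc(OCc2ccccc2)cc2c1C(=O)C[C@@H](c1ccc(OCc3ccccc3)c(-c3c(OCc4ccccc4)cc4oc(-c5ccc(OCc6ccccc6)cc5)cc(=O)c4c3OCc3ccccc3)c1)O2 | intermediate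
17 | (2S)-7-hydroxy-2-{4-hydroxy-3-[5,7-dihydroxy-2-(4-hydroxyphenyl)-4-oxo-4H-chromen-6-yl]phenyl}-5-methoxychroman-4-one | COc1cc(O)cc2c1C(=O)C[C@@H](c1ccc(O)c(-c3c(O)cc4oc(-c5ccc(O)cc5)cc(=O)c4c3O)c1)O2 | target

**Step count**

Total: 13 steps. Longest linear sequence: 9 steps (apigenin 4 through steps 3, 4, 5, 8, 9, 10, 11, 12, 13).

**Steps most likely to fail**

1. Step 10 (the proposed new method). Possible failures: poor facial selectivity at C2 because the very large styrene does not sit properly in the confined ion pair; erosion of configuration by acid re-ionisation of C2–O1; loss of the cation to Friedel–Crafts self-condensation; or sequestration of the acid by the flavone carbonyl. Fallback with known chemistry, setting out from 3 and 12 and returning at 16: the same three-component coupling is run with an achiral acid (TfOH, 2 mol%, HC(OMe)3, CH2Cl2, −20 °C) through acetal 13 to give the racemic 4-methoxyflavan F1. Hydrolysis as in step 11 gives the racemic flavan-4-ol F2, and Dess–Martin oxidation as in step 12 gives the racemic flavanone F3. F3 is then resolved kinetically by asymmetric transfer hydrogenation (RuCl[(R,R)-TsDPEN](p-cymene), HCO2H/Et3N 5:2, EtOAc, rt, stopped near half conversion). This catalyst is expected to reduce the 2R ketone faster, to the cis-(2R,4R)-flavan-4-ol F4, and to leave the 2S ketone, which is 16 and is separated from F4 by chromatography.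

2. Step 11. Possible failures: the C4 cation loses a proton from C3 to give the flav-3-ene, or alkylates the electron-rich ring A of another molecule, instead of being captured by water. Fallback, setting out from 14 and returning at 16, with steps 11 and 12 merged and no new compound (entry F0): oxidation of the benzylic methyl ether with DDQ (1.2 equiv, CH2Cl2/pH 7 buffer 10:1, 0 °C). Hydride abstraction from the doubly activated C4–H gives the aryl-stabilised methoxycarbenium ion, which water converts to the ketone with loss of methanol. The C2–H bond and the benzyl ethers are less activated and should react more slowly.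

3. Step 8. Possible failures: transmetalation at the arylpalladium iodide flanked by two benzyloxy groups is slow, so protodeboronation of 10 and reductive deiodination of 7 take over. Fallback, setting out from 9 and 7 and returning at 11: bromide 9 is stannylated (Me3SnSnMe3, Pd(PPh3)4, toluene, 100 °C) to 4-(benzyloxy)-3-(trimethylstannyl)benzaldehyde F5. F5 is then coupled with 7 in a copper-assisted Stille reaction (Pd(PPh3)4, CuI, CsF, DMF, 50 °C) to give 11. The stannane cannot undergo protodeboronation, and fluoride with CuI accelerates transmetalation to hindered partners.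

**Further compounds**

F1 | step 10 | racemic 7-(benzyloxy)-4,5-dimethoxy-2-aryl-chromane (racemic 14) | COc1cc(OCc2ccccc2)cc2c1C(OC)CC(c1ccc(OCc3ccccc3)c(-c3c(OCc4ccccc4)cc4oc(-c5ccc(OCc6ccccc6)cc5)cc(=O)c4c3OCc3ccccc3)c1)O2
F2 | step 10 | racemic 7-(benzyloxy)-5-methoxy-2-aryl-chroman-4-ol (racemic 15) | COc1cc(OCc2ccccc2)cc2c1C(O)CC(c1ccc(OCc3ccccc3)c(-c3c(OCc4ccccc4)cc4oc(-c5ccc(OCc6ccccc6)cc5)cc(=O)c4c3OCc3ccccc3)c1)O2
F3 | step 10 | racemic 7-(benzyloxy)-5-methoxy-2-aryl-chroman-4-one (racemic 16) | COc1cc(OCc2ccccc2)cc2c1C(=O)CC(c1ccc(OCc3ccccc3)c(-c3c(OCc4ccccc4)cc4oc(-c5ccc(OCc6ccccc6)cc5)cc(=O)c4c3OCc3ccccc3)c1)O2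
F4 | step 10 | cis-(2R,4R)-7-(benzyloxy)-5-methoxy-2-aryl-chroman-4-ol | COc1cc(OCc2ccccc2)cc2c1[C@H](O)C[C@H](c1ccc(OCc3ccccc3)c(-c3c(OCc4ccccc4)cc4oc(-c5ccc(OCc6ccccc6)cc5)cc(=O)c4c3OCc3ccccc3)c1)O2
F0 | step 11 | none | none
F5 | step 8 | 4-(benzyloxy)-3-(trimethylstannyl)benzaldehyde | O=Cc1ccc(OCc2ccccc2)c([Sn](C)(C)C)c1
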